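The earlier runs and the new flask stem from a simulated flask for substances that don't exist.

At early times, up to its first reading, the east run made Q at 0.112 h⁻¹ of the E charge, but between its last two readings at 0.00750 h⁻¹, slower by a factor of 14.9. I wanted that slowing for grey and blue, which have the same equivalents as east.

| flask | E | J | X | remark | time |
|---|---|---|---|---|---|
| north-east | 0.069 M | 0.60 equiv | 1.4 equiv | run made earlier |  |
| south-east | 0.069 M | 0.60 equiv | 2.2 equiv | run made earlier |  |
| east | 0.10 M | 0.60 equiv | 1 equiv | run made earlier |  |
| grey | 0.069 M | 0.600 equiv | 1.00 equiv |  | 15 h |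
| blue | 0.069 M | 0.600 equiv | 1.00 equiv |  | 30 h |

| run | time / h | E / % | Q / % | G / % |
|---|---|---|---|---|
| north-east | 5.00 | 20 | 48 | 20 |
| north-east | 10.0 | 13 | 60 | 18 |
| north-east | 15.0 | 11 | 68 | 19 |
| north-east | 20.0 | 3 | 71 | 15 |
| south-east | 1.33 | 29 | 31 | 13 |
| south-east | 3.00 | 14 | 54 | 13 |
| south-east | 8.00 | 6 | 76 | 10 |
| south-east | 20.0 | 3 | 86 | 8 |
| east | 2.50 | 26 | 28 | 22 |
| east | 6.00 | 23 | 40 | 22 |
| east | 12.0 | 14 | 51 | 23 |
| east | 20.0 | 11 | 57 | 23 |

(scatter of a reading: 2 percentage points)

- a reading of E is of its free form alone

* which of these there is most of at the end, counted by the E in it, grey (E / G / Q)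
* which of these there is most of at the end, counted by the E in it, blue (E / G / Q)
* how much there is at the end of the one of these that leads, in percent of the E charged: grey
* how much there is at the end of the one of these that leads, in percent of the E charged: blue

In east, G stood at 23% of the E charge, and I supposed that the rest of the 0.60 equiv of J had gone with X, one for one. That puts a ceiling on Q at 63.0% of the charge. The room under this ceiling fell from 12.0% at 12.0 h to 6.00% at 20.0 h, while the E outside G and Q moved from 26.0% to 20.0%. So I froze that pool and let the room decay as a pseudo-first-order quantity, with a half-life read as 8.00 h, rough given the scatter of 2 percentage points. I took the step to be bimolecular, so that dilution multiplies the rate by 0.690, and the half-life of the room in grey and blue is then 11.6 h, longer than in east. Grey at 15 h then stands where east stood at 10.3 h, which gave me 49.2% of Q, and blue 57.4%.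

The forecast said “Q leads in both”, with 46% for grey and 55% for blue, lower than my figures.

The flask gave Q in the lead in grey at 49.0%, and Q in the lead in blue at 56.6%, so the forecast stands within its tolerance.

    E + J → G (k = 22.0 M⁻¹ h⁻¹)
    X + J → L (k = 26.0 M⁻¹ h⁻¹)
    E + X → Q (k = 6.00 M⁻¹ h⁻¹)
    E ⇌ Z (K = 0.840, k = 2.50 h⁻¹)

Blue holds 56.6% of Q and, without the longer time, 49.0%, so the gap of 7.6 points to grey is the difference in time. Left ten times as long, blue reaches 62.9%, and the room under that went from 13.9% to 6.30%, a half-life of 13.1 h against my 11.6 h. For the same flask as blue read at 5.0 d, my half-life leaves a room of 0.0260%, so my reckoning puts Q at the ceiling of 63.0%. That flask gives 62.6%, with 0.25% of the X left.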